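## Analysis of the target

The target (C28H24O5) is a macrocyclic bis(bibenzyl): four benzene rings are tied into one 19-membered ring by two CH2CH2 bridges and two diaryl ether oxygens. Ring A is the hydroxyphenyl ring whose C1 carries the ethano bridge to ring D, whose C3 carries the ether oxygen to ring B and whose C4 carries a free OH. Ring B is a meta-phenylene (ether oxygen at C1, ethano bridge to ring C at C3). Ring C carries that bridge at C1, free OH groups at C3 and C4 and the ether oxygen to ring D at C5; ring D is a para-phenylene. There is no stereocentre and no stereogenic double bond, so every problem is constitutional. Both ethers are unsymmetrical and in both the ether carbon sits next to a free OH (ring A: C3–OAr beside C4–OH, with C1 para to C4; ring C: C5–OAr beside C4–OH). The catechol of ring C is air-sensitive under base, and three oxygens must end as free OH while two end as bridges. The hard points are the closure of the 19-membered ring and the ring A–O–ring B ether, which joins two electron-rich rings with no acceptor; the ring C–O–ring D ether can lean on a para acceptor on ring D. The feature used here: the ring A triad C4(OH)/C3(OAr)/C1(alkyl) is the twofold dehydrogenated form of a 2-aryloxy-4-alkylcyclohexanone, and the parent 4-alkylcyclohexanone is mirror-symmetric, so its two α-carbons are equivalent.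

## Retrosynthetic reasoning

21 to 20. The last cut removes only the two methyl groups on the C3 and C4 oxygens of ring C. They stay until the end because a free catechol would compete as a nucleophile in the ring closure and would not survive the oxidative step before it. The forward reaction is a Lewis-acid ether cleavage that leaves both diaryl ethers alone.

20 to 19. Ring A is taken back from the phenol to the cyclohexanone level: C4 becomes C=O, C3 an sp3 carbon bearing the aryloxy group, C1 an sp3 carbon bearing the bridge. No skeletal bond is cut, but the C3–O bond changes character, from an aryl–O bond that needs a metal or an acceptor to an alkyl–O bond next to a carbonyl group. The forward reaction must remove four hydrogens from ring A without touching the bibenzyl CH2 groups; palladium-catalysed aerobic dehydrogenation of cyclohexanones to phenols does this.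

19 to 18 (key disconnection). The bond between the α-carbon of the ring A ketone and the oxygen of ring B is cut, which opens the 19-membered ring. It is cut here and not at an ethano bridge because this is the one bond of the target without a good aromatic solution: both partners are electron-rich and the ring A carbon is flanked by an oxygen. In 18 the same carbon is a secondary α-bromo ketone, a very good SN2 electrophile. The gain is that ring closure and the difficult ether become one mild step, the seco compound needs no second activating or protecting group, and the sp3 ring A makes the chain more flexible. The forward reaction needs O-alkylation by a single phenoxide under high dilution.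

18 to 15. The bromine is removed. Ketone 15 has a mirror plane through C=O and C4, so bromination can give only one constitution. This symmetry alone places the ether oxygen at C3 of ring A (ortho to OH, meta to the bridge).

15 to 13, then to 8 and 11. The ring D–CH2CH2–ring A bridge is cut next to the benzylic carbon of ring D, as an olefin from aldehyde 8 and the ylide of phosphonium salt 11. Salt 11 brings ring A as a saturated, ketal-protected six-membered ring from the purchased alcohol 9 through iodide 10 and phosphine 2, so ring A is not aromatic before step 10. One hydrogenation of 13 saturates both olefins and frees the ring B phenol; acid then frees the ketone.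

8 to 6 and 7. The ring C–O–ring D ether is cut on the ring D side. There the para-formyl group of 7 activates displacement of fluoride by the ring C phenoxide and afterwards serves as the bridge carbon.

6 to 3 and 4. The ring B–CH2CH2–ring C bridge is cut as a stilbene from aldehyde 4 and phosphonium salt 3 (from 1 and 2). Aldehyde 4 already holds the three neighbouring oxygens of ring C with only the future ether oxygen free. The benzyl group on ring B keeps that phenol silent during the ether formation with 7 and is lost in the hydrogenation.

## Alternatives that were turned down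

Alternative 1: The textbook route. Disconnection: the ring A–CH2CH2–ring D bridge as a stilbene, with both diaryl ethers made beforehand on aromatic rings. Forward key step: intramolecular Wittig reaction of phosphonium aldehyde A1 under high dilution to the macrocyclic stilbene A2, then hydrogenation and demethylation to 21. It was turned down because the ring closure creates nothing but the ring. The ring A–O–ring B ether must still be made by a copper-mediated coupling of an ortho-methoxyphenol with an unactivated aryl bromide. Each diaryl ether half needs two benzylic carbons at different oxidation levels, and turning them into the ylide and aldehyde of A1 costs about five redox and activation steps that add no skeleton. The way to A1 is therefore several steps longer than the way to 18.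

Alternative 2: Disconnection: the same ring A–O–ring B bond, but on a fully aromatic ring A. Forward key step: intramolecular etherification of bromo phenol A3 with CuI (monovalent copper), an amino acid ligand and Cs2CO3 to the macrocyclic trimethyl ether A4, then demethylation to 21. It was turned down on mechanistic grounds. The aryl bromide of A3 is electron-rich and has a methoxy group ortho to the reacting carbon, the slowest substrate class for aryl halide activation at copper. The millimolar dilution needed for a 19-membered ring slows the catalyst–substrate encounter further. Temperatures above 100 °C and near-stoichiometric copper are then to be expected, with reductive loss of bromine as the competing process. A3 is also no shorter to reach than 18, since two olefins must be saturated and a benzyl group removed without palladium and hydrogen, which would take the bromine along.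

Alternative 3: Disconnection: the ring C–O–ring D bond by a union of two phenols of like polarity, in the manner of the presumed biosynthesis. Forward key step: two-electron oxidation (Tl(NO3)3 or anodic) of bisphenol A5, in which the ring D phenol oxygen attacks C5 of the oxidized 4-hydroxy-3-methoxyphenyl ring C to give A6, then demethylation to 21. It was turned down because nothing in A5 steers the attack to C5. The phenoxonium ion of a 4-alkyl-2-methoxyphenol is most electrophilic at C1 (para, giving a quinol ether) and at the methoxy-bearing C3 (giving an ortho-quinone ketal), and the ring D phenol is oxidized at a similar potential. The known remedy, two halogens ortho to each hydroxyl and a reductive work-up, adds halogenation and dehalogenation steps. A5 also still contains the difficult ring A–O–ring B ether.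

Key step: step 9

Assumption: 21 is achiral; intermediates with olefins (6, 8, 13) or stereocentres (16 to 19) are used as isomer mixtures, so their SMILES carry no descriptors; 1, 2, 4, 7 and 9 are taken as purchased.

## Route

Step 1
Reactants: 1 1-(benzyloxy)-3-(bromomethyl)benzene; 2 triphenylphosphine
Product: 3 [3-(benzyloxy)benzyl]triphenylphosphonium bromide
Conditions: toluene, 110 °C; the salt is filtered off
Reagents that add atoms: none
Why: SN2 quaternization of the phosphine by a primary benzylic bromide; the salt should precipitate from toluene.

Step 2
Reactants: 3 [3-(benzyloxy)benzyl]triphenylphosphonium bromide; 4 3-hydroxy-4,5-dimethoxybenzaldehyde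
Product: 6 5-{2-[3-(benzyloxy)phenyl]ethenyl}-2,3-dimethoxyphenol (E/Z mixture), via phosphonium ylide 5 (not isolated)
Conditions: 3 (1.2 equiv), KOtBu (2.3 equiv), THF, 0 °C; then 4, 0 °C to rt; aq NH4Cl
Reagents that add atoms: none
Why: Wittig olefination with a semi-stabilized benzylic ylide; the extra base holds the phenol of 4 as its potassium salt, which is meta to the formyl group and should not deactivate it; the olefin geometry is irrelevant because step 7 saturates it.

Step 3
Reactants: 6 5-{2-[3-(benzyloxy)phenyl]ethenyl}-2,3-dimethoxyphenol; 7 4-fluorobenzaldehyde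
Product: 8 4-(5-{2-[3-(benzyloxy)phenyl]ethenyl}-2,3-dimethoxyphenoxy)benzaldehyde (E/Z mixture)
Conditions: 7 (1.2 equiv), K2CO3, DMF, 110 °C
Reagents that add atoms: none
Why: Nucleophilic aromatic substitution (addition–elimination) of the fluoride para to the formyl group by the only free phenoxide; the ring B oxygen is benzylated and cannot compete.

Step 4
Reactants: 9 1,4-dioxaspiro[4.5]decan-8-ylmethanol
Product: 10 8-(iodomethyl)-1,4-dioxaspiro[4.5]decane
Conditions: I2, PPh3, imidazole, CH2Cl2, 0 °C to rt
Reagents that add atoms: iodine, [I][I]
Why: Appel-type iodination of a primary alcohol through its alkoxyphosphonium ion; imidazole takes up the acid, so the ketal should survive.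

Step 5
Reactants: 10 8-(iodomethyl)-1,4-dioxaspiro[4.5]decane; 2 triphenylphosphine
Product: 11 (1,4-dioxaspiro[4.5]decan-8-ylmethyl)triphenylphosphonium iodide
Conditions: MeCN, 82 °C, sealed tube; trituration with Et2O
Reagents that add atoms: none
Why: SN2 quaternization of the phosphine; the β-branch slows it, hence iodide as leaving group and prolonged heating.

Step 6
Reactants: 11 (1,4-dioxaspiro[4.5]decan-8-ylmethyl)triphenylphosphonium iodide; 8 4-(5-{2-[3-(benzyloxy)phenyl]ethenyl}-2,3-dimethoxyphenoxy)benzaldehyde
Product: 13 8-{2-[4-(5-{2-[3-(benzyloxy)phenyl]ethenyl}-2,3-dimethoxyphenoxy)phenyl]ethenyl}-1,4-dioxaspiro[4.5]decane (mixture of olefin isomers), via phosphonium ylide 12 (not isolated)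
Conditions: 11 (1.3 equiv), NaN(SiMe3)2, THF, −78 to 0 °C; then 8, −78 °C to rt
Reagents that add atoms: none
Why: Wittig olefination of an aromatic aldehyde by a non-stabilized ylide; 8 has no acidic proton, and the olefin geometry does not matter because step 7 saturates it.

Step 7
Reactants: 13 8-{2-[4-(5-{2-[3-(benzyloxy)phenyl]ethenyl}-2,3-dimethoxyphenoxy)phenyl]ethenyl}-1,4-dioxaspiro[4.5]decane
Product: 15 4-{2-[4-(5-{2-(3-hydroxyphenyl)ethyl}-2,3-dimethoxyphenoxy)phenyl]ethyl}cyclohexan-1-one, via ketal phenol 14 (not isolated)
Conditions: H2 (1 atm), 10% Pd/C, EtOAc–MeOH, rt; filtration; then 1 M aq HCl, THF, rt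
Reagents that add atoms: water, O
Why: Heterogeneous hydrogenation should saturate both olefins and cleave the benzyl ether by hydrogenolysis while arenes, diaryl ether and ketal stay; aqueous acid then hydrolyses the dioxolane to the ketone, whose oxygen comes from water.

Step 8
Reactants: 15 4-{2-[4-(5-{2-(3-hydroxyphenyl)ethyl}-2,3-dimethoxyphenoxy)phenyl]ethyl}cyclohexan-1-one
Product: 18 2-bromo-4-{2-[4-(5-{2-(3-hydroxyphenyl)ethyl}-2,3-dimethoxyphenoxy)phenyl]ethyl}cyclohexan-1-one (racemic cis/trans mixture), via bis(trimethylsilyl) compound 16 (not isolated), via silylated bromo ketone 17 (not isolated)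
Conditions: Me3SiOTf (2.4 equiv), Et3N, CH2Cl2, 0 °C; pentane, filtration, evaporation; then NBS (1.0 equiv), THF, −78 °C; then 1 M HCl, MeOH, 0 °C
Reagents that add atoms: N-bromosuccinimide, O=C1CCC(=O)N1Br; trimethylsilyl triflate, C[Si](C)(C)OS(=O)(=O)C(F)(F)F (silicon stays only in 16 and 17)
Why: α-Bromination of a ketone through its silyl enol ether; the two α-carbons of 15 are mirror images, so one constitution results, and the enol ether is far more nucleophilic toward NBS at −78 °C than the silylated ring B or ring C; acidic methanol then frees the phenol, and the new stereocentre needs no control.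

Step 9
Reactants: 18 2-bromo-4-{2-[4-(5-{2-(3-hydroxyphenyl)ethyl}-2,3-dimethoxyphenoxy)phenyl]ethyl}cyclohexan-1-one
Product: 19 macrocyclic ketone: the 19-membered ring of 21 with ring A as a cyclohexanone (C=O at the later C4, aryloxy on the adjacent sp3 carbon, bridge on the sp3 carbon para to C=O) and ring C as its 3,4-dimethyl ether (racemic diastereomer mixture)
Conditions: Cs2CO3 (3 equiv), MeCN, 60 °C; 18 added by syringe pump over 12 h, final 2 mM
Reagents that add atoms: none
Why: Cs2CO3 deprotonates the single phenol of 18 (ring B), and the caesium phenoxide displaces bromide at the carbon next to the ketone in an SN2 reaction that the adjacent C=O accelerates through overlap of its π* orbital with the C–Br σ* orbital. The closest known reaction type is the Williamson-type synthesis of 2-aryloxycyclohexanones from 2-halocyclohexanones and phenols with carbonate bases, run here intramolecularly as a macro-etherification. The step closes only the 19-membered ring, in a 19-exo-tet mode, and the sp3 carbons of ring A give the seco chain more freedom than a flat arene would. The new C–O stereocentre forms with inversion and, with the bridge-bearing carbon, gives racemic diastereomers; no control is needed because step 10 turns both carbons into arene carbons. The step needs O- over C-alkylation (caesium phenoxide in a polar aprotic solvent), substitution over loss of HBr or Favorskii contraction (weak carbonate base, no alkoxide, 60 °C) and ring closure over oligomerization (slow addition, 2 mM). Regiochemistry is not at stake, since 18 holds one phenol and one bromide whose position was fixed by the mirror symmetry of 15.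

Step 10
Reactants: 19 macrocyclic ketone
Product: 20 ring C 3,4-di-O-methyl ether of 21 (ring A phenol free)
Conditions: Pd(O2CCF3)2 (10 mol%), 2-(N,N-dimethylamino)pyridine (20 mol%), TsOH (40 mol%), O2 (1 atm), DMSO, 80 °C
Reagents that add atoms: none
Why: Palladium-catalysed aerobic dehydrogenation of a cyclohexanone to a phenol: divalent palladium forms a palladium enolate, β-hydride elimination introduces unsaturation, a second cycle and tautomerization give the arene, and O2 returns zerovalent palladium to the divalent state; both sp3 stereocentres of 19 vanish here.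

Step 11
Reactants: 20 ring C 3,4-di-O-methyl ether of 21
Product: 21 target macrocycle (ring A 4-OH, ring C 3,4-di-OH)
Conditions: BBr3 (6 equiv), CH2Cl2, −78 °C to rt; then MeOH, water
Reagents that add atoms: none
Why: Lewis-acid cleavage of aryl methyl ethers (boron binds the methoxy oxygen, bromide attacks the methyl carbon by SN2); the diaryl ethers offer no alkyl carbon and should stay intact.

## Compound list

1 | 1-(benzyloxy)-3-(bromomethyl)benzene | BrCc1cccc(OCc2ccccc2)c1 | starting material
2 | triphenylphosphine | c1ccc(cc1)P(c1ccccc1)c1ccccc1 | starting material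
3 | [3-(benzyloxy)benzyl]triphenylphosphonium bromide | [Br-].c1ccc(cc1)[P+](Cc1cccc(OCc2ccccc2)c1)(c1ccccc1)c1ccccc1 | intermediate
4 | 3-hydroxy-4,5-dimethoxybenzaldehyde | O=Cc1cc(O)c(OC)c(OC)c1 | starting material
5 | [3-(benzyloxy)benzylidene]triphenylphosphorane (ylide, not isolated) | c1ccc(cc1)P(=Cc1cccc(OCc2ccccc2)c1)(c1ccccc1)c1ccccc1 | intermediate
6 | 5-{2-[3-(benzyloxy)phenyl]ethenyl}-2,3-dimethoxyphenol (E/Z mixture) | COc1cc(C=Cc2cccc(OCc3ccccc3)c2)cc(O)c1OC | intermediate
7 | 4-fluorobenzaldehyde | O=Cc1ccc(F)cc1 | starting material
8 | 4-(5-{2-[3-(benzyloxy)phenyl]ethenyl}-2,3-dimethoxyphenoxy)benzaldehyde (E/Z mixture) | COc1cc(C=Cc2cccc(OCc3ccccc3)c2)cc(Oc2ccc(C=O)cc2)c1OC | intermediate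
9 | 1,4-dioxaspiro[4.5]decan-8-ylmethanol | OCC1CCC2(CC1)OCCO2 | starting material
10 | 8-(iodomethyl)-1,4-dioxaspiro[4.5]decane | ICC1CCC2(CC1)OCCO2 | intermediate
11 | (1,4-dioxaspiro[4.5]decan-8-ylmethyl)triphenylphosphonium iodide | [I-].c1ccc(cc1)[P+](CC1CCC2(CC1)OCCO2)(c1ccccc1)c1ccccc1 | intermediate
12 | (1,4-dioxaspiro[4.5]decan-8-ylmethylidene)triphenylphosphorane (ylide, not isolated) | c1ccc(cc1)P(=CC1CCC2(CC1)OCCO2)(c1ccccc1)c1ccccc1 | intermediate
13 | 8-{2-[4-(5-{2-[3-(benzyloxy)phenyl]ethenyl}-2,3-dimethoxyphenoxy)phenyl]ethenyl}-1,4-dioxaspiro[4.5]decane (olefin isomer mixture) | COc1cc(C=Cc2cccc(OCc3ccccc3)c2)cc(Oc2ccc(C=CC3CCC4(CC3)OCCO4)cc2)c1OC | intermediate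
14 | 3-{2-[3-(4-{2-(1,4-dioxaspiro[4.5]decan-8-yl)ethyl}phenoxy)-4,5-dimethoxyphenyl]ethyl}phenol (not isolated) | COc1cc(CCc2cccc(O)c2)cc(Oc2ccc(CCC3CCC4(CC3)OCCO4)cc2)c1OC | intermediate
15 | 4-{2-[4-(5-{2-(3-hydroxyphenyl)ethyl}-2,3-dimethoxyphenoxy)phenyl]ethyl}cyclohexan-1-one | COc1cc(CCc2cccc(O)c2)cc(Oc2ccc(CCC3CCC(=O)CC3)cc2)c1OC | intermediate
16 | trimethylsilyl enol ether of 15 with the ring B phenol as trimethylsilyl ether (racemic, not isolated) | COc1cc(CCc2cccc(O[Si](C)(C)C)c2)cc(Oc2ccc(CCC3CCC(O[Si](C)(C)C)=CC3)cc2)c1OC | intermediate
17 | ring B trimethylsilyl ether of 18 (isomer mixture, not isolated) | COc1cc(CCc2cccc(O[Si](C)(C)C)c2)cc(Oc2ccc(CCC3CCC(=O)C(Br)C3)cc2)c1OC | intermediate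
18 | 2-bromo-4-{2-[4-(5-{2-(3-hydroxyphenyl)ethyl}-2,3-dimethoxyphenoxy)phenyl]ethyl}cyclohexan-1-one (racemic cis/trans mixture) | COc1cc(CCc2cccc(O)c2)cc(Oc2ccc(CCC3CCC(=O)C(Br)C3)cc2)c1OC | intermediate
19 | macrocyclic ketone: ring A as 2-aryloxy-4-alkylcyclohexanone inside the 19-membered ring, ring C as 3,4-dimethyl ether (racemic diastereomer mixture) | O=C1CCC2CC1Oc1cccc(c1)CCc1cc(OC)c(OC)c(c1)Oc1ccc(cc1)CC2 | intermediate
20 | ring C 3,4-di-O-methyl ether of the target, ring A phenol free | Oc1ccc2cc1Oc1cccc(c1)CCc1cc(OC)c(OC)c(c1)Oc1ccc(cc1)CC2 | intermediate
21 | target macrocyclic bis(bibenzyl), ring A 4-OH, ring C 3,4-di-OH | Oc1ccc2cc1Oc1cccc(c1)CCc1cc(O)c(O)c(c1)Oc1ccc(cc1)CC2 | target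

## Step count and least certain steps

Total step count: 11. Longest linear sequence: 9 steps (steps 1, 2, 3, 6, 7, 8, 9, 10, 11); steps 4 and 5 form a two-step branch that joins at step 6.

Step 9 (key step). The most likely failure is oligomerization by intermolecular O-alkylation, because closure of a 19-membered ring onto a secondary carbon is slow. Base-induced loss of HBr or Favorskii contraction may also consume the bromo ketone while it waits for the phenoxide. The fallback replaces halide displacement under base by a neutral redox condensation. It sets out from 15: its bis(silyl) compound 16 is oxidized with mCPBA (Rubottom oxidation; CH2Cl2, NaHCO3, −20 °C; then dilute HCl in MeOH) to 2-hydroxy-4-{2-[4-(5-{2-(3-hydroxyphenyl)ethyl}-2,3-dimethoxyphenoxy)phenyl]ethyl}cyclohexan-1-one F1. F1 is then closed by an intramolecular Mitsunobu etherification (PPh3, diisopropyl azodicarboxylate, toluene, high dilution), in which the ring B phenol displaces the activated α-hydroxyl with inversion. This comes back to the route at 19.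

Step 10. The most likely failure is stalling after the first dehydrogenation, because the aryloxy group next to the ketone hinders palladium enolate formation. Cleavage of the alkyl–O bond under the acidic oxidative conditions would reopen the macrocycle. The fallback is a stepwise, stoichiometric dehydrogenation through an isolated enone. From 19, kinetic enolization away from the aryloxy carbon (LiN(SiMe3)2, THF, −78 °C) and PhSeCl should give the α'-(phenylselanyl) derivative of the macrocyclic ketone F2. H2O2 (pyridine, CH2Cl2, 0 °C) then gives, by selenoxide syn-elimination, the macrocyclic enone with the double bond on the unsubstituted side of the ketone F3. DDQ (cat. TsOH, dioxane, 90 °C) removes the last two hydrogens and the route is rejoined at 20.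

Step 8. The most likely failure is bromination of an electron-rich arene (ring C or the silylated ring B), or double bromination if the silyl enol ether is partly hydrolysed before NBS is added. The fallback uses no electrophilic halogen and raises ring A by one oxidation level before ring closure. From 15 via 16, Saegusa–Ito oxidation (Pd(OAc)2, MeCN, rt; acidic work-up) gives 4-{2-[4-(5-{2-(3-hydroxyphenyl)ethyl}-2,3-dimethoxyphenoxy)phenyl]ethyl}cyclohex-2-en-1-one F4. Alkaline H2O2 (NaOH, MeOH, 0 °C) gives the corresponding 2,3-epoxy ketone F5. With Cs2CO3 in DMF under high dilution, the ring B phenoxide should open the epoxide at the carbon next to the ketone, with loss of water, to the macrocyclic 2-aryloxycyclohex-2-enone F6. DDQ in dioxane (90 °C) then removes the remaining two hydrogens, and the route is rejoined at 20.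

Step 5. The most likely failure is incomplete quaternization at the β-branched iodide, which leaves too little ylide for step 6. The fallback is a Julia–Kocienski olefination. From 10, 1-phenyl-1H-tetrazole-5-thiol and K2CO3 (DMF) give 5-[(1,4-dioxaspiro[4.5]decan-8-ylmethyl)sulfanyl]-1-phenyl-1H-tetrazole F7. (NH4)6Mo7O24 and H2O2 (EtOH) give 5-[(1,4-dioxaspiro[4.5]decan-8-ylmethyl)sulfonyl]-1-phenyl-1H-tetrazole F8. Its potassium salt (KN(SiMe3)2, THF, −78 °C) with aldehyde 8 gives 13, where the route is rejoined.

## Further compounds

F1 | step 9 | 2-hydroxy-4-{2-[4-(5-{2-(3-hydroxyphenyl)ethyl}-2,3-dimethoxyphenoxy)phenyl]ethyl}cyclohexan-1-one | COc1cc(CCc2cccc(O)c2)cc(Oc2ccc(CCC3CCC(=O)C(O)C3)cc2)c1OC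
F2 | step 10 | α'-(phenylselanyl) derivative of macrocyclic ketone 19 | O=C1C([Se]c3ccccc3)CC2CC1Oc1cccc(c1)CCc1cc(OC)c(OC)c(c1)Oc1ccc(cc1)CC2
F3 | step 10 | macrocyclic enone, ring A as 6-aryloxy-4-alkylcyclohex-2-en-1-one | O=C1C=CC2CC1Oc1cccc(c1)CCc1cc(OC)c(OC)c(c1)Oc1ccc(cc1)CC2
F4 | step 8 | 4-{2-[4-(5-{2-(3-hydroxyphenyl)ethyl}-2,3-dimethoxyphenoxy)phenyl]ethyl}cyclohex-2-en-1-one | COc1cc(CCc2cccc(O)c2)cc(Oc2ccc(CCC3CCC(=O)C=C3)cc2)c1OC
F5 | step 8 | 5-{2-[4-(5-{2-(3-hydroxyphenyl)ethyl}-2,3-dimethoxyphenoxy)phenyl]ethyl}-7-oxabicyclo[4.1.0]heptan-2-one | COc1cc(CCc2cccc(O)c2)cc(Oc2ccc(CCC3CCC(=O)C4OC34)cc2)c1OC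
F6 | step 8 | macrocyclic enone, ring A as 2-aryloxy-4-alkylcyclohex-2-en-1-one | O=C1CCC2C=C1Oc1cccc(c1)CCc1cc(OC)c(OC)c(c1)Oc1ccc(cc1)CC2
F7 | step 5 | 5-[(1,4-dioxaspiro[4.5]decan-8-ylmethyl)sulfanyl]-1-phenyl-1H-tetrazole | S(CC1CCC2(CC1)OCCO2)c1nnnn1-c1ccccc1
F8 | step 5 | 5-[(1,4-dioxaspiro[4.5]decan-8-ylmethyl)sulfonyl]-1-phenyl-1H-tetrazole | O=S(=O)(CC1CCC2(CC1)OCCO2)c1nnnn1-c1ccccc1
A1 | alternative 1 | seco phosphonium aldehyde (ring A 4-methoxy-3-aryloxybenzaldehyde, ring D benzylic phosphonium bromide) | [Br-].COc1ccc(C=O)cc1Oc1cccc(c1)CCc1cc(OC)c(OC)c(c1)Oc1ccc(cc1)C[P+](c1ccccc1)(c1ccccc1)c1ccccc1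
A2 | alternative 1 | macrocyclic stilbene trimethyl ether | COc1ccc2cc1Oc1cccc(c1)CCc1cc(OC)c(OC)c(c1)Oc1ccc(cc1)C=C2
A3 | alternative 2 | seco bromo phenol (ring A 3-bromo-4-methoxyphenyl, ring B free phenol) | COc1ccc(CCc2ccc(Oc3cc(CCc4cccc(O)c4)cc(OC)c3OC)cc2)cc1Br
A4 | alternative 2 | macrocyclic trimethyl ether of the target | COc1ccc2cc1Oc1cccc(c1)CCc1cc(OC)c(OC)c(c1)Oc1ccc(cc1)CC2
A5 | alternative 3 | seco bisphenol (ring D 4-hydroxyphenyl, ring C 4-hydroxy-3-methoxyphenyl, ring A methyl ether) | COc1ccc(CCc2ccc(O)cc2)cc1Oc1cccc(c1)CCc1ccc(O)c(OC)c1
A6 | alternative 3 | macrocycle with ring C 4-OH free, ring C 3-OMe and ring A 4-OMe | COc1ccc2cc1Oc1cccc(c1)CCc1cc(OC)c(O)c(c1)Oc1ccc(cc1)CC2
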